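## Retrosynthetic overview

1. The tetramer is cut at its centre, the ring B C1–C7' bond. This gives aryl bromide 12 (rings A and B, used as an aryltitanium) and α-aryloxy aldehyde 28 (rings C and D), joined by a Felkin–Anh carbonyl arylation that gives the erythro carbinol directly.
2. Enabling feature: ring B C1 is the one ring carbon para to the ether oxygen and flanked by two CH, so it is bought as the C–Br of 4-bromo-2,6-dimethoxyphenol. C7' is a carbinol carbon whose neighbour C8' bears the aryloxy group and a set stereocentre, so C7' can be an aldehyde carbon and C8' steers the incoming aryl group.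
3. Each half takes its C8–O or C8'–O aryl ether by Mitsunobu inversion on one chiral-pool unit, methyl (R)-3-silyloxy-2-hydroxypropanoate. The ring A–C7 bond is made by the same titanium-mediated arylation, which sets C7.
4. Ring order: rings A to D are bought as arenes. The only ring made is the dihydrofuran ring, by dirhodium-carbenoid C–H insertion (C2–C3 bond, step 13) and C3 epimerisation to trans. The enal is carried as a diethyl acetal installed by Suzuki–Miyaura coupling.
5. After the union, one global desilylation and acetal hydrolysis gives the target.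

Key step: step 21

Labels: ring A is the 4-hydroxy-3-methoxyphenyl ring and C7–C8–C9 its glycerol chain. Ring B is the central 3,5-dimethoxy-4-oxyphenyl ring and C7'–C8'–C9' its chain. Ring C is the second 3,5-dimethoxy-4-oxyphenyl ring. Ring D is the benzo ring of the 2,3-dihydrobenzofuran (O1, C2, C3, 3-CH2O, 7-OMe, side chain at C5). TBS is tert-butyldimethylsilyl and TIPS is triisopropylsilyl.

Assumption: Rh2(S-PTTL)4 is taken to give the (2R) configuration at the aryl-bearing carbon in step 13, by analogy with related aryldiazoacetate C–H insertions; if the facial sense were opposite, the catalyst made from (R)-tert-leucine would be used with no other change.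

## Route

Step 1
Reactants: 1 methyl (R)-2,2-dimethyl-1,3-dioxolane-4-carboxylate
Product: 2 methyl (R)-2,3-dihydroxypropanoate
Conditions: Dowex 50W (H+ form), MeOH, rt
Reagents that add atoms: none
Why: Acid-catalysed transacetalisation of the isopropylidene acetal to methanol frees the diol without touching the ester or the stereocentre.

Step 2
Reactants: 2 methyl (R)-2,3-dihydroxypropanoate
Product: 3 methyl (R)-3-[(tert-butyldimethylsilyl)oxy]-2-hydroxypropanoate
Conditions: TBSCl (1.05 equiv), imidazole, CH2Cl2, 0 °C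
Reagents that add atoms: tert-butyldimethylsilyl chloride, CC(C)(C)[Si](C)(C)Cl
Why: Kinetically selective silylation of the primary hydroxyl over the secondary α-ester hydroxyl is standard for glycerate esters.

Step 3
Reactants: 3 methyl (R)-3-[(tert-butyldimethylsilyl)oxy]-2-hydroxypropanoate; 4 4-bromo-2,6-dimethoxyphenol
Product: 5 methyl (S)-2-(4-bromo-2,6-dimethoxyphenoxy)-3-[(tert-butyldimethylsilyl)oxy]propanoate
Conditions: PPh3, DIAD, THF, 0 °C to rt
Reagents that add atoms: none
Why: Mitsunobu etherification, in which the phenoxide displaces the oxyphosphonium at the activated ester α-carbon by SN2, so the (R)-alcohol gives the (S)-aryl ether and fixes C8.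

Step 4
Reactants: 5 methyl (S)-2-(4-bromo-2,6-dimethoxyphenoxy)-3-[(tert-butyldimethylsilyl)oxy]propanoate
Product: 6 (S)-2-(4-bromo-2,6-dimethoxyphenoxy)-3-[(tert-butyldimethylsilyl)oxy]propanal
Conditions: i-Bu2AlH (1.1 equiv), CH2Cl2, −78 °C; MeOH, then aq. potassium sodium tartrate; used crude
Reagents that add atoms: none
Why: Partial reduction of the α-aryloxy ester stops at the tetrahedral aluminium hemiacetal at −78 °C and gives the aldehyde on work-up, which is used at once to keep C8 intact.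

Step 5
Reactants: 7 4-bromo-2-methoxyphenol
Product: 8 (4-bromo-2-methoxyphenoxy)triisopropylsilane
Conditions: TIPSCl, imidazole, DMF, rt
Reagents that add atoms: triisopropylsilyl chloride, CC(C)[Si](Cl)(C(C)C)C(C)C
Why: Standard phenol silylation gives a base-stable ether that survives bromine–lithium exchange.

Step 6
Reactants: 8 (4-bromo-2-methoxyphenoxy)triisopropylsilane; 6 (S)-2-(4-bromo-2,6-dimethoxyphenoxy)-3-[(tert-butyldimethylsilyl)oxy]propanal
Product: 11 (1R,2S)-2-(4-bromo-2,6-dimethoxyphenoxy)-3-[(tert-butyldimethylsilyl)oxy]-1-[3-methoxy-4-(triisopropylsilyloxy)phenyl]propan-1-ol, via aryllithium 9 (not isolated), via aryltitanium triisopropoxide 10 (not isolated)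
Conditions: 8, n-BuLi, THF, −78 °C; ClTi(OiPr)3, −78 to −40 °C; then 6, −78 to −30 °C; aq. NH4Cl
Reagents that add atoms: none
Why: Bromine–lithium exchange and transmetalation give an aryltitanium triisopropoxide that adds to the aldehyde under Felkin–Anh (non-chelation) control with the C8–OAr bond anti to the incoming aryl, so C8 sets the new C7 stereocentre anti (erythro, 7R), and the titanium reagent does not exchange with the aryl bromide of 6.

Step 7
Reactants: 11 (1R,2S)-2-(4-bromo-2,6-dimethoxyphenoxy)-3-[(tert-butyldimethylsilyl)oxy]-1-[3-methoxy-4-(triisopropylsilyloxy)phenyl]propan-1-ol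
Product: 12 the 1-O-TBS ether of 11 (left-half aryl bromide; 7-O-TBS, 9-O-TBS, ring A 4-O-TIPS; 7R,8S)
Conditions: TBSOTf, 2,6-lutidine, CH2Cl2, −78 to 0 °C
Reagents that add atoms: tert-butyldimethylsilyl trifluoromethanesulfonate, CC(C)(C)[Si](C)(C)OS(=O)(=O)C(F)(F)F
Why: The silyl triflate with 2,6-lutidine silylates the hindered secondary benzylic alcohol without epimerisation and removes the only acidic proton before the second exchange.

Step 8
Reactants: 13 4-hydroxy-3,5-dimethoxybenzaldehyde (syringaldehyde)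
Product: 14 3,5-dimethoxy-4-(triisopropylsilyloxy)benzaldehyde
Conditions: TIPSCl, imidazole, DMAP (cat.), DMF, 40 °C
Reagents that add atoms: triisopropylsilyl chloride, CC(C)[Si](Cl)(C(C)C)C(C)C
Why: Silylation blocks the ring C phenol with a group that is stable to the base, palladium and rhodium steps that follow and is removable later by fluoride.

Step 9
Reactants: 14 3,5-dimethoxy-4-(triisopropylsilyloxy)benzaldehyde
Product: 15 [3,5-dimethoxy-4-(triisopropylsilyloxy)phenyl]methanol
Conditions: NaBH4, MeOH/THF, 0 °C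
Reagents that add atoms: none
Why: Borohydride reduction of the aldehyde to the benzylic alcohol leaves the aryl silyl ether untouched.

Step 10
Reactants: 7 4-bromo-2-methoxyphenol
Product: 16 4-bromo-2-iodo-6-methoxyphenol
Conditions: N-iodosuccinimide, CF3CO2H (cat.), MeCN, 0 °C to rt
Reagents that add atoms: N-iodosuccinimide, O=C1CCC(=O)N1I
Why: Electrophilic aromatic iodination goes ortho to the free hydroxyl, the strongest director, because the para position carries bromine.

Step 11
Reactants: 15 [3,5-dimethoxy-4-(triisopropylsilyloxy)phenyl]methanol; 16 4-bromo-2-iodo-6-methoxyphenol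
Product: 17 [4-[(4-bromo-2-iodo-6-methoxyphenoxy)methyl]-2,6-dimethoxyphenoxy]triisopropylsilane
Conditions: PPh3, DIAD, THF, 0 °C to rt
Reagents that add atoms: none
Why: Mitsunobu etherification of a primary benzylic alcohol with an acidic phenol gives the aryl benzyl ether under neutral conditions that spare the electron-rich benzylic position.

Step 12
Reactants: 17 [4-[(4-bromo-2-iodo-6-methoxyphenoxy)methyl]-2,6-dimethoxyphenoxy]triisopropylsilane; 18 ethyl diazoacetate
Product: 19 ethyl 2-[5-bromo-2-[[3,5-dimethoxy-4-(triisopropylsilyloxy)phenyl]methoxy]-3-methoxyphenyl]-2-diazoacetate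
Conditions: Pd(PPh3)4 (5 mol%), Ag2CO3 (0.5 equiv), Et3N, toluene, rt
Reagents that add atoms: none
Why: Palladium-catalysed cross-coupling of an aryl iodide with ethyl diazoacetate (C–H arylation with retention of the diazo group) takes place at C–I, into which zerovalent palladium inserts far faster than into C–Br at room temperature.

Step 13
Reactants: 19 ethyl 2-[5-bromo-2-[[3,5-dimethoxy-4-(triisopropylsilyloxy)phenyl]methoxy]-3-methoxyphenyl]-2-diazoacetate
Product: 20 ethyl (2R,3S)-5-bromo-2-[3,5-dimethoxy-4-(triisopropylsilyloxy)phenyl]-7-methoxy-2,3-dihydro-1-benzofuran-3-carboxylate (cis)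
Conditions: Rh2(S-PTTL)4 [dirhodium tetrakis(N-phthaloyl-(S)-tert-leucinate)] (1 mol%), toluene, −60 °C, slow addition of 19
Reagents that add atoms: none
Why: Intramolecular 1,5 C–H insertion of the donor/acceptor dirhodium carbenoid into the doubly activated OCH2Ar methylene closes the dihydrofuran ring with cis selectivity, and the chiral carboxylate ligands choose the enantiotopic hydrogen and so set C2 as R.

Step 14
Reactants: 20 ethyl (2R,3S)-5-bromo-2-[3,5-dimethoxy-4-(triisopropylsilyloxy)phenyl]-7-methoxy-2,3-dihydro-1-benzofuran-3-carboxylate (cis)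
Product: 21 ethyl (2R,3R)-5-bromo-2-[3,5-dimethoxy-4-(triisopropylsilyloxy)phenyl]-7-methoxy-2,3-dihydro-1-benzofuran-3-carboxylate (trans)
Conditions: NaOEt (0.2 equiv), EtOH/THF, 0 °C to rt
Reagents that add atoms: none
Why: Catalytic ethoxide epimerises the acidic C3–H (ester α and benzylic) to the thermodynamically favoured 2,3-trans ester while C2 is not epimerisable, so C3 is set relative to C2.

Step 15
Reactants: 21 ethyl (2R,3R)-5-bromo-2-[3,5-dimethoxy-4-(triisopropylsilyloxy)phenyl]-7-methoxy-2,3-dihydro-1-benzofuran-3-carboxylate (trans)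
Product: 22 [(2R,3S)-5-bromo-2-[3,5-dimethoxy-4-(triisopropylsilyloxy)phenyl]-7-methoxy-2,3-dihydro-1-benzofuran-3-yl]methanol
Conditions: i-Bu2AlH (2.5 equiv), CH2Cl2, −78 to 0 °C; aq. potassium sodium tartrate
Reagents that add atoms: none
Why: Hydride reduction of the ester to the primary alcohol, with the aryl bromide and the silyl ether inert.

Step 16
Reactants: 22 [(2R,3S)-5-bromo-2-[3,5-dimethoxy-4-(triisopropylsilyloxy)phenyl]-7-methoxy-2,3-dihydro-1-benzofuran-3-yl]methanol
Product: 23 the O-TBS ether of 22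
Conditions: TBSCl, imidazole, DMF, rt
Reagents that add atoms: tert-butyldimethylsilyl chloride, CC(C)(C)[Si](C)(C)Cl
Why: Standard silylation of the primary alcohol.

Step 17
Reactants: 23 the O-TBS ether of 22; 24 (E)-2-(3,3-diethoxyprop-1-en-1-yl)-4,4,5,5-tetramethyl-1,3,2-dioxaborolane
Product: 25 [4-[(2R,3S)-3-[[(tert-butyldimethylsilyl)oxy]methyl]-5-[(E)-3,3-diethoxyprop-1-en-1-yl]-7-methoxy-2,3-dihydro-1-benzofuran-2-yl]-2,6-dimethoxyphenoxy]triisopropylsilane
Conditions: Pd(OAc)2 (5 mol%), SPhos (10 mol%), K3PO4, THF/H2O, 50 °C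
Reagents that add atoms: none
Why: Suzuki–Miyaura coupling of the aryl bromide with the (E)-alkenylboronate proceeds with retention of alkene geometry and installs the enal as its base-stable diethyl acetal.

Step 18
Reactants: 25 [4-[(2R,3S)-3-[[(tert-butyldimethylsilyl)oxy]methyl]-5-[(E)-3,3-diethoxyprop-1-en-1-yl]-7-methoxy-2,3-dihydro-1-benzofuran-2-yl]-2,6-dimethoxyphenoxy]triisopropylsilane
Product: 26 4-[(2R,3S)-3-[[(tert-butyldimethylsilyl)oxy]methyl]-5-[(E)-3,3-diethoxyprop-1-en-1-yl]-7-methoxy-2,3-dihydro-1-benzofuran-2-yl]-2,6-dimethoxyphenol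
Conditions: Bu4NF (1.05 equiv), THF, 0 °C; AcOH quench
Reagents that add atoms: none
Why: Fluoride cleaves the aryl silyl ether much faster than the β-branched primary alkyl TBS ether, so one equivalent at 0 °C frees only the phenol.

Step 19
Reactants: 26 4-[(2R,3S)-3-[[(tert-butyldimethylsilyl)oxy]methyl]-5-[(E)-3,3-diethoxyprop-1-en-1-yl]-7-methoxy-2,3-dihydro-1-benzofuran-2-yl]-2,6-dimethoxyphenol; 3 methyl (R)-3-[(tert-butyldimethylsilyl)oxy]-2-hydroxypropanoate
Product: 27 methyl (S)-3-[(tert-butyldimethylsilyl)oxy]-2-[4-[(2R,3S)-3-[[(tert-butyldimethylsilyl)oxy]methyl]-5-[(E)-3,3-diethoxyprop-1-en-1-yl]-7-methoxy-2,3-dihydro-1-benzofuran-2-yl]-2,6-dimethoxyphenoxy]propanoate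
Conditions: PPh3, DIAD, toluene/THF, 0 °C to rt
Reagents that add atoms: none
Why: Mitsunobu etherification with SN2 inversion at the ester α-carbon sets C8' as S, as in step 3, under non-acidic conditions that spare the acetal.

Step 20
Reactants: 27 methyl (S)-3-[(tert-butyldimethylsilyl)oxy]-2-[4-[(2R,3S)-3-[[(tert-butyldimethylsilyl)oxy]methyl]-5-[(E)-3,3-diethoxyprop-1-en-1-yl]-7-methoxy-2,3-dihydro-1-benzofuran-2-yl]-2,6-dimethoxyphenoxy]propanoate
Product: 28 (S)-3-[(tert-butyldimethylsilyl)oxy]-2-[4-[(2R,3S)-3-[[(tert-butyldimethylsilyl)oxy]methyl]-5-[(E)-3,3-diethoxyprop-1-en-1-yl]-7-methoxy-2,3-dihydro-1-benzofuran-2-yl]-2,6-dimethoxyphenoxy]propanal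
Conditions: i-Bu2AlH (1.1 equiv), CH2Cl2, −78 °C; MeOH, then aq. potassium sodium tartrate; used crude
Reagents that add atoms: none
Why: Partial reduction to the aldehyde as in step 4, with the acetal, the alkene and the silyl ethers inert to i-Bu2AlH at −78 °C.

Step 21
Reactants: 12 the 1-O-TBS ether of 11 (left-half aryl bromide); 28 (S)-3-[(tert-butyldimethylsilyl)oxy]-2-[4-[(2R,3S)-3-[[(tert-butyldimethylsilyl)oxy]methyl]-5-[(E)-3,3-diethoxyprop-1-en-1-yl]-7-methoxy-2,3-dihydro-1-benzofuran-2-yl]-2,6-dimethoxyphenoxy]propanal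
Product: 31 protected tetramer with free 7'-OH (7-O/9-O/9'-O/3-CH2O-tetra-TBS; ring A 4-O-TIPS; enal as diethyl acetal; 7R,8S,7'R,8'S;2R,3S), via aryllithium 29 (not isolated), via aryltitanium triisopropoxide 30 (not isolated)
Conditions: 12 (1.3 equiv), t-BuLi (2.6 equiv), THF/Et2O, −78 °C; ClTi(OiPr)3, −78 to −40 °C; then 28, −78 to −20 °C; aq. NH4Cl
Reagents that add atoms: none
Why: Bromine–lithium exchange at ring B C1 of 12 (its only halogen, para to the ether oxygen and flanked by two CH) and transmetalation give a weakly basic, weakly Lewis acidic aryltitanium triisopropoxide, whose aryl group is transferred to the aldehyde carbon C7' of 28 through a four-centre addition. The closest known reaction type is the non-chelation-controlled (Felkin–Anh) 1,2-addition of organotitanium triisopropoxides to α-alkoxy aldehydes, already used in step 6. No ring is closed; the step forms the ring B C1–C7' bond, joins the two halves into the complete carbon skeleton and creates the last stereocentre. C7' is controlled by the neighbouring C8' stereocentre: the C8'–OAr bond stands anti to the incoming aryl group and the aryl passes the C8' hydrogen, not the CH2OTBS group, which should give the anti (erythro, 7'R,8'S) carbinol. The step needs diastereofacial selectivity, chemoselectivity for the aldehyde and configurational integrity at the enolisable C8'; the non-chelating titanium centre, the bulk of the 2,6-dimethoxyphenoxy group and the low basicity of the reagent at low temperature should secure these, and the acetal, silyl ethers and alkene of 28 are inert.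

Step 22
Reactants: 31 protected tetramer with free 7'-OH
Product: 33 CNP0192639.1 (target), via desilylated diethyl acetal 32 (not isolated)
Conditions: Bu4NF (8 equiv), AcOH (8 equiv), THF, 0 °C to rt; then 1 M aq. HCl to pH 2–3, 0 °C, 30 min
Reagents that add atoms: water, O
Why: Buffered fluoride removes the four TBS groups and the aryl TIPS group while the acetal is stable, and brief aqueous acid then hydrolyses the conjugated diethyl acetal to the (E)-enal without ionising the benzylic alcohols.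

## Compound list

1 | methyl (R)-2,2-dimethyl-1,3-dioxolane-4-carboxylate | COC(=O)[C@H]1COC(C)(C)O1 | starting material
2 | methyl (R)-2,3-dihydroxypropanoate | COC(=O)[C@H](O)CO | intermediate
3 | methyl (R)-3-[(tert-butyldimethylsilyl)oxy]-2-hydroxypropanoate | COC(=O)[C@H](O)CO[Si](C)(C)C(C)(C)C | intermediate
4 | 4-bromo-2,6-dimethoxyphenol | COc1cc(Br)cc(OC)c1O | starting material
5 | methyl (S)-2-(4-bromo-2,6-dimethoxyphenoxy)-3-[(tert-butyldimethylsilyl)oxy]propanoate | COC(=O)[C@@H](Oc1c(OC)cc(Br)cc1OC)CO[Si](C)(C)C(C)(C)C | intermediate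
6 | (S)-2-(4-bromo-2,6-dimethoxyphenoxy)-3-[(tert-butyldimethylsilyl)oxy]propanal | O=C[C@@H](Oc1c(OC)cc(Br)cc1OC)CO[Si](C)(C)C(C)(C)C | intermediate
7 | 4-bromo-2-methoxyphenol | COc1cc(Br)ccc1O | starting material
8 | (4-bromo-2-methoxyphenoxy)triisopropylsilane | COc1cc(Br)ccc1O[Si](C(C)C)(C(C)C)C(C)C | intermediate
9 | [3-methoxy-4-(triisopropylsilyloxy)phenyl]lithium (not isolated) | COc1cc([Li])ccc1O[Si](C(C)C)(C(C)C)C(C)C | intermediate
10 | [3-methoxy-4-(triisopropylsilyloxy)phenyl]titanium triisopropoxide (not isolated) | COc1cc([Ti](OC(C)C)(OC(C)C)OC(C)C)ccc1O[Si](C(C)C)(C(C)C)C(C)C | intermediate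
11 | (1R,2S)-2-(4-bromo-2,6-dimethoxyphenoxy)-3-[(tert-butyldimethylsilyl)oxy]-1-[3-methoxy-4-(triisopropylsilyloxy)phenyl]propan-1-ol (erythro) | COc1cc([C@@H](O)[C@H](CO[Si](C)(C)C(C)(C)C)Oc2c(OC)cc(Br)cc2OC)ccc1O[Si](C(C)C)(C(C)C)C(C)C | intermediate
12 | 1-O-TBS ether of 11: (1R,2S)-2-(4-bromo-2,6-dimethoxyphenoxy)-1,3-bis[(tert-butyldimethylsilyl)oxy]-1-[3-methoxy-4-(triisopropylsilyloxy)phenyl]propane | COc1cc([C@@H](O[Si](C)(C)C(C)(C)C)[C@H](CO[Si](C)(C)C(C)(C)C)Oc2c(OC)cc(Br)cc2OC)ccc1O[Si](C(C)C)(C(C)C)C(C)C | intermediate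
13 | 4-hydroxy-3,5-dimethoxybenzaldehyde (syringaldehyde) | COc1cc(C=O)cc(OC)c1O | starting material
14 | 3,5-dimethoxy-4-(triisopropylsilyloxy)benzaldehyde | COc1cc(C=O)cc(OC)c1O[Si](C(C)C)(C(C)C)C(C)C | intermediate
15 | [3,5-dimethoxy-4-(triisopropylsilyloxy)phenyl]methanol | COc1cc(CO)cc(OC)c1O[Si](C(C)C)(C(C)C)C(C)C | intermediate
16 | 4-bromo-2-iodo-6-methoxyphenol | COc1cc(Br)cc(I)c1O | intermediate
17 | [4-[(4-bromo-2-iodo-6-methoxyphenoxy)methyl]-2,6-dimethoxyphenoxy]triisopropylsilane | COc1cc(COc2c(I)cc(Br)cc2OC)cc(OC)c1O[Si](C(C)C)(C(C)C)C(C)C | intermediate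
18 | ethyl diazoacetate | CCOC(=O)C=[N+]=[N-] | starting material
19 | ethyl 2-[5-bromo-2-[[3,5-dimethoxy-4-(triisopropylsilyloxy)phenyl]methoxy]-3-methoxyphenyl]-2-diazoacetate | CCOC(=O)C(=[N+]=[N-])c1cc(Br)cc(OC)c1OCc1cc(OC)c(O[Si](C(C)C)(C(C)C)C(C)C)c(OC)c1 | intermediate
20 | ethyl (2R,3S)-5-bromo-2-[3,5-dimethoxy-4-(triisopropylsilyloxy)phenyl]-7-methoxy-2,3-dihydro-1-benzofuran-3-carboxylate (cis) | COc1cc([C@@H]2Oc3c(OC)cc(Br)cc3[C@@H]2C(=O)OCC)cc(OC)c1O[Si](C(C)C)(C(C)C)C(C)C | intermediate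
21 | ethyl (2R,3R)-5-bromo-2-[3,5-dimethoxy-4-(triisopropylsilyloxy)phenyl]-7-methoxy-2,3-dihydro-1-benzofuran-3-carboxylate (trans) | COc1cc([C@@H]2Oc3c(OC)cc(Br)cc3[C@H]2C(=O)OCC)cc(OC)c1O[Si](C(C)C)(C(C)C)C(C)C | intermediate
22 | [(2R,3S)-5-bromo-2-[3,5-dimethoxy-4-(triisopropylsilyloxy)phenyl]-7-methoxy-2,3-dihydro-1-benzofuran-3-yl]methanol (trans) | COc1cc([C@@H]2Oc3c(OC)cc(Br)cc3[C@H]2CO)cc(OC)c1O[Si](C(C)C)(C(C)C)C(C)C | intermediate
23 | O-TBS ether of 22: [4-[(2R,3S)-5-bromo-3-[[(tert-butyldimethylsilyl)oxy]methyl]-7-methoxy-2,3-dihydro-1-benzofuran-2-yl]-2,6-dimethoxyphenoxy]triisopropylsilane | COc1cc([C@@H]2Oc3c(OC)cc(Br)cc3[C@H]2CO[Si](C)(C)C(C)(C)C)cc(OC)c1O[Si](C(C)C)(C(C)C)C(C)C | intermediate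
24 | (E)-2-(3,3-diethoxyprop-1-en-1-yl)-4,4,5,5-tetramethyl-1,3,2-dioxaborolane | CCOC(OCC)/C=C/B1OC(C)(C)C(C)(C)O1 | starting material
25 | [4-[(2R,3S)-3-[[(tert-butyldimethylsilyl)oxy]methyl]-5-[(E)-3,3-diethoxyprop-1-en-1-yl]-7-methoxy-2,3-dihydro-1-benzofuran-2-yl]-2,6-dimethoxyphenoxy]triisopropylsilane | COc1cc([C@@H]2Oc3c(OC)cc(/C=C/C(OCC)OCC)cc3[C@H]2CO[Si](C)(C)C(C)(C)C)cc(OC)c1O[Si](C(C)C)(C(C)C)C(C)C | intermediate
26 | 4-[(2R,3S)-3-[[(tert-butyldimethylsilyl)oxy]methyl]-5-[(E)-3,3-diethoxyprop-1-en-1-yl]-7-methoxy-2,3-dihydro-1-benzofuran-2-yl]-2,6-dimethoxyphenol | COc1cc([C@@H]2Oc3c(OC)cc(/C=C/C(OCC)OCC)cc3[C@H]2CO[Si](C)(C)C(C)(C)C)cc(OC)c1O | intermediate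
27 | methyl (S)-3-[(tert-butyldimethylsilyl)oxy]-2-[4-[(2R,3S)-3-[[(tert-butyldimethylsilyl)oxy]methyl]-5-[(E)-3,3-diethoxyprop-1-en-1-yl]-7-methoxy-2,3-dihydro-1-benzofuran-2-yl]-2,6-dimethoxyphenoxy]propanoate | COC(=O)[C@@H](Oc1c(OC)cc([C@@H]2Oc3c(OC)cc(/C=C/C(OCC)OCC)cc3[C@H]2CO[Si](C)(C)C(C)(C)C)cc1OC)CO[Si](C)(C)C(C)(C)C | intermediate
28 | (S)-3-[(tert-butyldimethylsilyl)oxy]-2-[4-[(2R,3S)-3-[[(tert-butyldimethylsilyl)oxy]methyl]-5-[(E)-3,3-diethoxyprop-1-en-1-yl]-7-methoxy-2,3-dihydro-1-benzofuran-2-yl]-2,6-dimethoxyphenoxy]propanal | O=C[C@@H](Oc1c(OC)cc([C@@H]2Oc3c(OC)cc(/C=C/C(OCC)OCC)cc3[C@H]2CO[Si](C)(C)C(C)(C)C)cc1OC)CO[Si](C)(C)C(C)(C)C | intermediate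
29 | aryllithium from 12, lithium at ring B C1 (not isolated) | COc1cc([C@@H](O[Si](C)(C)C(C)(C)C)[C@H](CO[Si](C)(C)C(C)(C)C)Oc2c(OC)cc([Li])cc2OC)ccc1O[Si](C(C)C)(C(C)C)C(C)C | intermediate
30 | aryltitanium triisopropoxide from 29, titanium at ring B C1 (not isolated) | COc1cc([C@@H](O[Si](C)(C)C(C)(C)C)[C@H](CO[Si](C)(C)C(C)(C)C)Oc2c(OC)cc([Ti](OC(C)C)(OC(C)C)OC(C)C)cc2OC)ccc1O[Si](C(C)C)(C(C)C)C(C)C | intermediate
31 | protected tetramer with free 7'-OH: ring A 4-O-TIPS; 7-O-TBS, 9-O-TBS, 9'-O-TBS and 3-CH2O-TBS ethers; enal as diethyl acetal; (7R,8S,7'R,8'S; dihydrobenzofuran 2R,3S) | COc1cc([C@@H](O[Si](C)(C)C(C)(C)C)[C@H](CO[Si](C)(C)C(C)(C)C)Oc2c(OC)cc([C@@H](O)[C@H](CO[Si](C)(C)C(C)(C)C)Oc3c(OC)cc([C@@H]4Oc5c(OC)cc(/C=C/C(OCC)OCC)cc5[C@H]4CO[Si](C)(C)C(C)(C)C)cc3OC)cc2OC)ccc1O[Si](C(C)C)(C(C)C)C(C)C | intermediate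
32 | fully desilylated diethyl acetal of the target (not isolated) | COc1cc([C@@H](O)[C@H](CO)Oc2c(OC)cc([C@@H](O)[C@H](CO)Oc3c(OC)cc([C@@H]4Oc5c(OC)cc(/C=C/C(OCC)OCC)cc5[C@H]4CO)cc3OC)cc2OC)ccc1O | intermediate
33 | CNP0192639.1 | COc1cc([C@@H](O)[C@H](CO)Oc2c(OC)cc([C@@H](O)[C@H](CO)Oc3c(OC)cc([C@@H]4Oc5c(OC)cc(/C=C/C=O)cc5[C@H]4CO)cc3OC)cc2OC)ccc1O | target

## Step count and risks

Total step count: 22. Longest linear sequence: 14 steps (13 to 33 through steps 8, 9 and 11 to 22).

The three steps most likely to fail: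

Step 21 (key step). What may go wrong: insufficient facial selectivity in the aryl transfer to the α-aryloxy aldehyde, or loss of the aldehyde by enolisation (epimerisation at C8', β-elimination of silanolate) before the C–C bond forms. The fallback changes the oxidation level of C7' and sets out from ester 27 and aryl bromide 12. Ester 27 is converted with MeNH(OMe)·HCl and i-PrMgCl (THF, −20 °C) into the Weinreb amide F1. The aryllithium 29 made from 12 (t-BuLi, THF, −78 °C) is acylated by F1 to give the aryl ketone F2. Chelation-controlled reduction of F2 with Zn(BH4)2 (Et2O, −30 °C), in which zinc bridges the ketone oxygen and the C8' aryloxy oxygen and hydride enters anti to the CH2OTBS group, should give the erythro alcohol. The route is rejoined at 31.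

Step 13. What may go wrong: poor discrimination between the enantiotopic benzylic hydrogens by the chiral dirhodium catalyst, so that the dihydrobenzofuran forms with low enantiomeric purity. The fallback replaces asymmetric catalysis by resolution and sets out from diazo ester 19. Insertion with achiral Rh2(OAc)4 (CH2Cl2, rt) gives the ester as a racemate, that is 20 together with its enantiomer F3. Epimerisation with NaOEt gives 21 together with its enantiomer F4, and i-Bu2AlH gives 22 together with its enantiomer F5. Esterification with (S)-2-methoxy-2-phenylacetic acid (DCC, DMAP, CH2Cl2) gives the diastereomeric esters F6 (from 22) and F7 (from F5), which are separated by chromatography. Ester F6 is cleaved with i-Bu2AlH (CH2Cl2, −78 °C) and the route is rejoined at 22.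

Step 19. What may go wrong: slow SN2 displacement of the oxyphosphonium by the hindered 2,6-dimethoxyphenol on a valuable intermediate, so that elimination or alkylation of the hydrazide takes over. The fallback uses a preformed sulfonate and sets out from hydroxy ester 3 and phenol 26. Ester 3 is converted with Tf2O and 2,6-lutidine (CH2Cl2, −78 °C) into the triflate F8. The phenoxide of 26 (K2CO3, MeCN, 0 °C) displaces the triflate with inversion, and the route is rejoined at 27.

## Further compounds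

F1 | step 21 | (S)-N-methoxy-N-methyl amide corresponding to ester 27 (Weinreb amide) | CON(C)C(=O)[C@@H](Oc1c(OC)cc([C@@H]2Oc3c(OC)cc(/C=C/C(OCC)OCC)cc3[C@H]2CO[Si](C)(C)C(C)(C)C)cc1OC)CO[Si](C)(C)C(C)(C)C
F2 | step 21 | aryl ketone, the 7'-oxo analogue of 31 (7R,8S,8'S; 2R,3S) | COc1cc([C@@H](O[Si](C)(C)C(C)(C)C)[C@H](CO[Si](C)(C)C(C)(C)C)Oc2c(OC)cc(C(=O)[C@H](CO[Si](C)(C)C(C)(C)C)Oc3c(OC)cc([C@@H]4Oc5c(OC)cc(/C=C/C(OCC)OCC)cc5[C@H]4CO[Si](C)(C)C(C)(C)C)cc3OC)cc2OC)ccc1O[Si](C(C)C)(C(C)C)C(C)C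
F3 | step 13 | enantiomer of 20, ethyl (2S,3R)-5-bromo-2-[3,5-dimethoxy-4-(triisopropylsilyloxy)phenyl]-7-methoxy-2,3-dihydro-1-benzofuran-3-carboxylate | COc1cc([C@H]2Oc3c(OC)cc(Br)cc3[C@H]2C(=O)OCC)cc(OC)c1O[Si](C(C)C)(C(C)C)C(C)C
F4 | step 13 | enantiomer of 21, ethyl (2S,3S)-5-bromo-2-[3,5-dimethoxy-4-(triisopropylsilyloxy)phenyl]-7-methoxy-2,3-dihydro-1-benzofuran-3-carboxylate | COc1cc([C@H]2Oc3c(OC)cc(Br)cc3[C@@H]2C(=O)OCC)cc(OC)c1O[Si](C(C)C)(C(C)C)C(C)C
F5 | step 13 | enantiomer of 22, [(2S,3R)-5-bromo-2-[3,5-dimethoxy-4-(triisopropylsilyloxy)phenyl]-7-methoxy-2,3-dihydro-1-benzofuran-3-yl]methanol | COc1cc([C@H]2Oc3c(OC)cc(Br)cc3[C@@H]2CO)cc(OC)c1O[Si](C(C)C)(C(C)C)C(C)C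
F6 | step 13 | (S)-2-methoxy-2-phenylacetate of 22 | COc1cc([C@@H]2Oc3c(OC)cc(Br)cc3[C@H]2COC(=O)[C@@H](OC)c4ccccc4)cc(OC)c1O[Si](C(C)C)(C(C)C)C(C)C
F7 | step 13 | (S)-2-methoxy-2-phenylacetate of F5 | COc1cc([C@H]2Oc3c(OC)cc(Br)cc3[C@@H]2COC(=O)[C@@H](OC)c4ccccc4)cc(OC)c1O[Si](C(C)C)(C(C)C)C(C)C
F8 | step 19 | methyl (R)-3-[(tert-butyldimethylsilyl)oxy]-2-[(trifluoromethylsulfonyl)oxy]propanoate | COC(=O)[C@H](OS(=O)(=O)C(F)(F)F)CO[Si](C)(C)C(C)(C)C
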